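- The target stood at 2.2% of the charge after 60.0 s on Tuesday and 2.7% on Wednesday, against 7.4% and 7.5% of solvolysis product, so I asked first how much starting material had reacted by 2.0 min in the closed, stirred flasks south-east, east and north-west.

all flasks: starting material 0.020 M; gas 1.2 mM (held)
- Tuesday's: solid second nucleophile 0.019 M; run made earlier
- Wednesday's: solid second nucleophile 0.038 M; run made earlier
- south-east: solid second nucleophile 0.0180 M; time 2.0 min
- east: solid second nucleophile 0.0270 M; time 2.0 min
- north-west: solid second nucleophile 0.0400 M; time 2.0 min

| run | time / s | starting material / % | target / % | solvolysis product / % | other capture product / % |
|---|---|---|---|---|---|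
| Tuesday's | 10.0 | 98.1 | 0.6 | 1.0 | 0.2 |
| Tuesday's | 15.0 | 97.3 | 0.8 | 2.2 | 0 |
| Tuesday's | 30.0 | 95.0 | 1.6 | 4.4 | 0 |
| Tuesday's | 60.0 | 89.4 | 2.2 | 7.4 | 0.5 |
| Wednesday's | 12.0 | 97.8 | 0.3 | 1.2 | 0.1 |
| Wednesday's | 25.0 | 95.3 | 0.7 | 3.0 | 0.5 |
| Wednesday's | 40.0 | 93.4 | 1.9 | 4.7 | 0.4 |
| Wednesday's | 50.0 | 91.4 | 2.5 | 6.1 | 0.3 |
| Wednesday's | 60.0 | 90.0 | 2.7 | 7.5 | 0 |

(standard deviation of a reading: 0.3 percentage points)

- the numbers in the tables scatter with a standard deviation of 0.3 percentage points
- at the start none of the solid second nucleophile is in solution
- at the start none of the gas is in solution
- a reading or a percentage of target counts all its forms, free or not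

1. which of these there is most of at the end, counted by the starting material in it, south-east (target / starting material / other capture product / solvolysis product)
2. which of these there is most of at the end, counted by the starting material in it, east (target / starting material / other capture product / solvolysis product)
3. which of these there is most of at the end, counted by the starting material in it, north-west (target / starting material / other capture product / solvolysis product)
4. how much there is at the end of the one of these that leads, in percent of the starting material charged: south-east
5. how much there is at the end of the one of these that leads, in percent of the starting material charged: east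
6. how much there is at the end of the one of these that leads, in percent of the starting material charged: north-west

- My first estimate read Tuesday's last fraction of starting material as a first-order decay, and that gave a half-life of 6.19 min.
- My objection was that Wednesday's flask took twice Tuesday's charge of solid second nucleophile, so this figure might belong to Tuesday's flask and no other. But the two last readings of starting material lay 0.6 percentage points apart, with a scatter of 0.3 points on each, and Wednesday's flask was the higher one, so I saw no push from the solid.
- I therefore pooled both readings into one half-life of the starting material, 6.38 min, the time in which the fraction of the charge left falls to 0.5 of its value.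
- My next objection was that the solid and the gas start undissolved, so the flask changes during a run and the decay might not keep one pace. I tested this on Tuesday's flask at 30.0 s: the half-life gave 94.7% and the reading was 95.0%, which lies within the scatter.
- Counting half-lives, 2.0 min was 0.314 of one, which gave my estimate of 80.5% of the charge left in each of the three flasks.
- My last doubt was whether a product could lead instead. The reckoned loss came to 19.5%, less than the reckoned remainder, so by my estimate the starting material led whichever product took that loss.
- The forecast also named starting material as the leader, at 80.5% in south-east, 80.5% in east and 80.5% in north-west: “The slow step is therefore activation of the starting material, and neither nucleophile enters it.”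
- The flasks gave starting material in the lead, at 80.6% in south-east, 80.6% in east and 80.6% in north-west, against my 80.5%. Target reached 4.88% in south-east and 4.88% in north-west.

    starting material → intermediate (k = 0.00180 s⁻¹)
    first nucleophile + intermediate → target (k = 540 M⁻¹ s⁻¹)
    second nucleophile + intermediate → other capture product (k = 21.0 M⁻¹ s⁻¹)
    intermediate → solvolysis product (k = 1.80 s⁻¹)
    solid second nucleophile ⇌ second nucleophile, rate k5*(cs5 - [second nucleophile]) while solid is left; crystals form when [second nucleophile] > cs5 (solubility = 15.0 mM, k = 0.00750 s⁻¹)
    gas ⇌ first nucleophile, rate k6*(csat - [first nucleophile]) (kL = 1.20 s⁻¹)
    crystals ⇌ target, rate k7*(cs7 - [target]) while solid is left; crystals form when [target] > cs7 (solubility = 8.30 mM, k = 0.970 s⁻¹)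

- North-west kept 80.6% of its starting material because of the time given, not because of its charge of solid. The same flask left for 20.0 min held 11.5%, where my half-life counts 3.13 half-lives and gives 11.4%. The rate-limiting step, starting material to intermediate, gives by itself a half-life of the starting material of 6.4 min, long against 2.0 min.
- The flask east read at 30 s is 0.0784 of a half-life, so my reckoning gave 94.7% of the charge there. The computed flask holds 94.7%.

(All runs stem from a simulated flask from invented constants, and the scatter is random.)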